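Compound numbers 1–15 are fixed by the steps below and are used throughout; 15 is the target.

## Analysis of the target

Target 15 is a 2-aryl-2,3-dihydro-1-benzofuran neolignan. Ring A (the benzo ring) carries an acetyl group at C5, para to the ring oxygen O1, and a methoxy group at C7. The dihydrofuran ring carries a 4-hydroxy-3,5-dimethoxyphenyl group (ring B) at C2 and a hydroxymethyl group at C3. The two stereocentres are adjacent: C2 is S, C3 is R, and the aryl and hydroxymethyl groups lie on opposite faces of the five-membered ring (trans), which is also the more stable arrangement. The sensitive points are three: the C2–O1 bond, a para-hydroxybenzylic aryl ether that can ionise through a quinone methide under acid or strong base and so lose the C2 configuration; the enolisable, reducible methyl ketone; and the oxidisable free phenol. The difficulty is therefore not the trans relationship as such, but fixing the absolute configuration at one centre, relaying it cleanly to the other, and getting the acetyl group past the steps that build the ring. The plan rests on the substitution at C3, which bears ring A carbon C3a and a one-carbon oxygenated arm and sits next to the O1–C2(aryl) carbon. Read this way, O1–C2–C3 plus the exocyclic carbon is the O1–C2–C3–C4 segment of a flavanone in which carbonyl carbon C4 has been pushed out of the ring by a shift of aromatic carbon C4a from C4 to C3.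

## Retrosynthetic reasoning

**Acetyl group (15 to 12 and 13).** The first cut is the C5–acetyl bond, leading to aryl bromide 12 and stannane 13, with enol ether 14 as the masked ketone. A methyl aryl ketone would not survive the two steps before it: the oxidant of the ring contraction attacks such ketones at their α-carbon, and the hydride step would reduce it. A bromine atom is inert to both and sits para to O1, where halogenation of a phenol places it without extra effort. The forward reaction has to couple an electron-rich aryl bromide in the presence of a free phenol and a free alcohol, then unmask the ketone under acid mild enough not to ionise the C2–O1 bond.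

**Oxidation level of the arm and the phenol (12 to 11).** No skeletal bond is cut here. The hydroxymethyl group is traced to a methyl ester and the phenol to its pivalate, both in ester 11. One hydride treatment should adjust both, so the protecting group costs no separate step.

**C3–C3a bond (11 to 8, through 9 and 10).** This is the central disconnection. The C3–C3a bond is cut in the sense of a 1,2-shift: C3a returns to the ester carbon, which becomes the ring carbonyl C4 of flavanone 8. The other ring bonds (O1–C2, C2–C3, O1–C7a) could each be made by a cyclisation, but each would need either both stereocentres in an open-chain precursor or a stereoselective ring closure. The shift instead converts the target ring into a six-membered ketone with one stereocentre and creates the second centre stereospecifically. The forward reaction must functionalise C3 of enol ether 9 with a trivalent iodine leaving group anti to the aryl group, giving 10, and then move C4a to C3 with inversion so that the ester ends trans to the aryl group.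

**C2–aryl bond (8 to 4 and 7).** Flavanone 8 is cut between C2 and ring B, giving planar chromone 4 and boronic acid 7. Cutting O1–C2 instead (a chalcone cyclisation) would give the same ring, but that closure is reversible and has no dependable catalytic enantiocontrol for an unactivated substrate. The C2–aryl cut joins the two aromatic halves at the stereogenic carbon and sets C2 with a chiral ligand. It is the only step of the route that needs external asymmetric induction.

**Chromone ring (4 to 2 to 1, through 3).** Chromone 4 is opened at O1–C2 and C2–C3, which removes one carbon and leaves acetophenone 2, with enaminone 3 as the intermediate. The bromine of 2 is taken off the position para to the hydroxyl group, giving commercial acetophenone 1. Both forward steps are standard and regiochemically unambiguous.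

**Boronic acid (7 to 6 to 5).** Boronic acid 7 comes from pinacol ester 6 by diol cleavage, and 6 from commercial phenol 5 by O-acylation. The pivalate is chosen because it lowers the electron density of ring B during the oxidation and is removed by the hydride step that is needed anyway.

## Alternatives that were turned down

**Alternative 1:** Both bonds to C2 inside the heterocycle, O1–C2 and C2–C3, are cut. Ring A supplies O1 and C3 as an ortho-quinone methide, released by base from sulfone A1, and C2 arrives with ring B as the benzylide of chiral sulfonium salt A2, of the hand appropriate for the 2S,3R product. In the forward step the ylide carbon adds to the exocyclic carbon of the quinone methide (C2–C3), and the phenoxide then displaces the sulfide at C2 (O1–C2). The product is bis-silyl ether A3, one fluoride treatment from 15.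
- For: it is the most convergent plan, makes two ring bonds and both stereocentres in one flask, and gives trans by the anti-periplanar closure of the betaine. The acetyl group is present from the start, so no late cross-coupling and no tin are needed. On these points it is stronger than the chosen route.
- Against: the quinone methide from A1 carries a CH2OSi group on its exocyclic carbon, and such alkyl-type quinone methides tautomerise easily to ortho-vinylphenols. The benzylide can also epoxidise the aryl methyl ketone. Absolute control would rest on a stoichiometric chiral sulfide and on a semi-stabilised, electron-rich benzylide attacking a transient acceptor, where face selectivity is hard to predict. A2, a para-silyloxybenzyl sulfonium salt, is itself prone to ionise.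
- Comparison: the chosen route gives up convergence in the ring-forming step. In return it sets its one independent stereocentre with a catalyst on a stable, planar substrate and relays it by a stereospecific shift.

**Alternative 2:** The C3–C3a bond and the C–O bond of the hydroxymethyl arm are cut. The precursor is diazonium salt A4, an aryl ether of an enantioenriched 1-arylallyl alcohol. In the forward step sodium 2,2,6,6-tetramethylpiperidin-1-olate reduces the diazonium group by single-electron transfer. The ring A aryl radical closes 5-exo-trig onto the internal alkene carbon, and the resulting primary radical is trapped by the nitroxide formed in the reduction, giving alkoxyamine A5. Cleavage of the N–O bond with Zn in acetic acid and desilylation would end at 15.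
- For: it forms the same C3–C3a bond as the chosen route, under neutral and mild conditions that tolerate the acetyl group, so again no late Stille coupling is needed. It oxygenates the arm in the same step, and C2 is fixed before ring closure. On functional-group tolerance it is stronger.
- Against: C3 is set only by 1,2-induction from C2 in an early, fast transition state. Trans should be preferred but not reliably so, and a C3 centre without an acidifying group cannot be corrected afterwards. A4 is costly to make: it needs an invertive O-alkylation of a phenol flanked by a methoxy group and a nitrogen substituent, at a carbon that scrambles by ionisation or allylic transposition, plus nitration, reduction and diazotisation. Two deprotections follow the key step, so the route is estimated at ten steps or more.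
- Comparison: in place of mildness, the chosen route offers a relay by inversion whose product is also the thermodynamic epimer next to an ester, so a stereochemical leak at C3 can be repaired.

**Alternative 3:** The O1–C7a bond is cut. Open-chain fluoroarene A6 already carries both stereocentres. KOtBu deprotonates the C2 carbinol, the alkoxide attacks C7a (para to the acetyl group), and fluoride leaves through a Meisenheimer adduct in a 5-exo closure to give A7. Acid removal of the trityl and methoxymethyl groups would give 15.
- For: the ring closure cannot disturb either stereocentre, the acetyl group is used productively as the activating group, and no late carbon–carbon bond formation is needed. On the stereochemical security of the ring closure it is stronger than the chosen route.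
- Against: all the stereochemical work moves into A6, a syn-configured 1,2-diaryl-1,3-diol with differentiated hydroxyl groups. That needs an auxiliary- or catalyst-controlled aldol-type construction, a reduction and several protecting-group steps, so the route is clearly longer. The substitution itself is marginal: the C–F carbon is activated by one para-acyl group only and is shielded and deactivated by the ortho-methoxy group. The base that forms the alkoxide also enolises the methyl ketone, which turns the activator into a donor and opens aldol pathways. The final acidic deprotection exposes the para-hydroxybenzylic C2–O1 bond to ionisation.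
- Comparison: the chosen route reaches the ring in fewer steps and keeps strong base away from the ketone, at the price of introducing the acetyl group last.

Key step: step 6

Assumption 1: boronate 5 is treated as a purchasable compound.
Assumption 2: the ligand enantiomer in step 5 is assigned by transferring the facial sense of this catalyst on cyclic enones to the chromone, which points to the (R)-ligand for the 2S flavanone; if the chromone shows the opposite sense, the mirror-image ligand is used and nothing else changes.

## Route

Step 1
Reactants: 1 2'-hydroxy-3'-methoxyacetophenone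
Product: 2 5'-bromo-2'-hydroxy-3'-methoxyacetophenone
Conditions: NBS (1.05 equiv), MeCN, 0 °C to rt
Reagents that add atoms: N-bromosuccinimide, O=C1CCC(=O)N1Br
Why: Electrophilic aromatic bromination; the hydroxyl group directs para (both its ortho positions are occupied) and the acetyl group directs meta to the same carbon, so a single regioisomer is expected, as in the bromination of related ortho-methoxyphenols.

Step 2
Reactants: 2 5'-bromo-2'-hydroxy-3'-methoxyacetophenone
Product: 4 6-bromo-8-methoxy-4H-chromen-4-one, via enaminone 3 (not isolated)
Conditions: Me2NCH(OMe)2, toluene, 100 °C; then conc. HCl, CH2Cl2, 40 °C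
Reagents that add atoms: N,N-dimethylformamide dimethyl acetal, COC(OC)N(C)C
Why: Enaminone route to chromones: condensation of the methyl ketone with the formamide acetal gives 3, and acid promotes conjugate addition of the phenol oxygen followed by loss of dimethylamine; the bromide and the methyl ether are inert.

Step 3
Reactants: 5 2,6-dimethoxy-4-(4,4,5,5-tetramethyl-1,3,2-dioxaborolan-2-yl)phenol
Product: 6 2,6-dimethoxy-4-(4,4,5,5-tetramethyl-1,3,2-dioxaborolan-2-yl)phenyl pivalate
Conditions: PivCl, Et3N, DMAP (cat.), CH2Cl2, 0 °C to rt
Reagents that add atoms: pivaloyl chloride, CC(C)(C)C(=O)Cl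
Why: DMAP-catalysed O-acylation of the hindered phenol; the pinacol boronate tolerates amine base and acyl chloride.

Step 4
Reactants: 6 2,6-dimethoxy-4-(4,4,5,5-tetramethyl-1,3,2-dioxaborolan-2-yl)phenyl pivalate
Product: 7 [3,5-dimethoxy-4-(pivaloyloxy)phenyl]boronic acid
Conditions: NaIO4, NH4OAc, acetone/H2O, rt
Reagents that add atoms: water, O
Why: Oxidative cleavage of the pinacol released in the hydrolysis equilibrium drives the boronate to the free boronic acid; the near-neutral medium leaves the aryl pivalate intact.

Step 5
Reactants: 4 6-bromo-8-methoxy-4H-chromen-4-one; 7 [3,5-dimethoxy-4-(pivaloyloxy)phenyl]boronic acid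
Product: 8 (2S)-6-bromo-2-[3,5-dimethoxy-4-(pivaloyloxy)phenyl]-8-methoxychroman-4-one
Conditions: Pd(OCOCF3)2 (5 mol %), (R)-t-BuPyOx (6 mol %), NH4PF6 (30 mol %), H2O (5 equiv), ClCH2CH2Cl, 60 °C, air
Reagents that add atoms: none
Why: Asymmetric conjugate addition of an arylboronic acid to a chromone with cationic divalent palladium and a pyridine-oxazoline ligand: transmetallation, face-selective insertion of the C2=C3 bond into the aryl–palladium bond under control of the ligand tert-butyl group, and protonolysis of the palladium enolate by water; the cycle stays at divalent palladium, so the C–Br bond should not be touched.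

Step 6
Reactants: 8 (2S)-6-bromo-2-[3,5-dimethoxy-4-(pivaloyloxy)phenyl]-8-methoxychroman-4-one
Product: 11 methyl (2S,3S)-5-bromo-2-[3,5-dimethoxy-4-(pivaloyloxy)phenyl]-7-methoxy-2,3-dihydro-1-benzofuran-3-carboxylate, via C4 enol ether 9 (not isolated), via trans C3 iodane ketal 10 (not isolated)
Conditions: PhI(OAc)2 (1.2 equiv), conc. H2SO4 (1 equiv), HC(OMe)3, 0 °C to rt
Reagents that add atoms: trimethyl orthoformate, COC(OC)OC
Why: Acid and the orthoformate convert ketone 8 into its C3=C4 methyl enol ether 9, whose C3 attacks the trivalent iodine centre of PhI(OAc)2 on the face away from the C2 aryl group while methanol caps C4, giving ketal 10 with a pseudo-equatorial C3–iodine bond antiperiplanar to the C4–C4a ring bond. Ring A carbon C4a then shifts from C4 to C3 with inversion at C3 and expulsion of iodobenzene (reduction to monovalent iodine is the driving force), and the dimethoxycarbenium ion left at C4 loses one methyl group to end as the methyl ester. The closest known reaction type is the oxidative 1,2-aryl shift of aryl ketones to arylalkanoic esters with hypervalent iodine or Tl(NO3)3 in an orthoformate, in its flavanone version that gives methyl trans-2-aryl-2,3-dihydrobenzofuran-3-carboxylates. The dihydrofuran ring is not closed by a cyclisation: it arises by ring contraction, the six-membered pyranone losing C4 from the ring as the C3–C3a bond forms. The new C3 stereocentre is controlled by the existing C2 centre, since iodination anti to the aryl group followed by invertive migration leaves the ester trans to the aryl group, which is also the thermodynamically preferred arrangement. The step needs migration of C4a in preference to migration of ring B from C2 and to dehydrogenation across C2–C3; the two oxygen atoms at C4 that stabilise the cation left behind, the ring oxygen ortho to the migrating carbon and the electron-poor pivalate on ring B should secure this. It also needs C2 to keep its configuration, which the non-basic medium and the weakly donating pivaloyloxyaryl group should ensure, and the bromine stands where an acetyl group would itself be attacked by the oxidant.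

Step 7
Reactants: 11 methyl (2S,3S)-5-bromo-2-[3,5-dimethoxy-4-(pivaloyloxy)phenyl]-7-methoxy-2,3-dihydro-1-benzofuran-3-carboxylate
Product: 12 4-[(2S,3R)-5-bromo-3-(hydroxymethyl)-7-methoxy-2,3-dihydro-1-benzofuran-2-yl]-2,6-dimethoxyphenol
Conditions: LiAlH4 (3 equiv), THF, 0 °C; aq. potassium sodium tartrate work-up
Reagents that add atoms: none
Why: Hydride reduction of the methyl ester to the primary alcohol and reductive cleavage of the aryl pivalate in one operation; no stereocentre is touched (the C3 descriptor changes from S to R only because the substituent priorities change), and an aryl bromide is reduced only slowly at 0 °C.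

Step 8
Reactants: 12 4-[(2S,3R)-5-bromo-3-(hydroxymethyl)-7-methoxy-2,3-dihydro-1-benzofuran-2-yl]-2,6-dimethoxyphenol; 13 tributyl(1-ethoxyvinyl)stannane
Product: 15 1-[(2S,3R)-2-(4-hydroxy-3,5-dimethoxyphenyl)-3-(hydroxymethyl)-7-methoxy-2,3-dihydro-1-benzofuran-5-yl]ethanone, via aryl enol ether 14 (not isolated)
Conditions: Pd(PPh3)4 (5 mol %), toluene, 100 °C; then 1 M HCl, THF, rt
Reagents that add atoms: tributyl(1-ethoxyvinyl)stannane (13), CCOC(=C)[Sn](CCCC)(CCCC)CCCC; water, O
Why: Stille coupling (oxidative addition of zerovalent palladium into the C–Br bond, transmetallation from tin, reductive elimination) gives the α-ethoxystyrene 14 as an acetyl equivalent under neutral conditions that tolerate the free phenol and alcohol; dilute acid hydrolyses the enol ether at rt much faster than the benzylic C2–O1 bond can ionise.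

## Compound list

1 | 2'-hydroxy-3'-methoxyacetophenone | CC(=O)c1cccc(OC)c1O | starting material
2 | 5'-bromo-2'-hydroxy-3'-methoxyacetophenone | CC(=O)c1cc(Br)cc(OC)c1O | intermediate
3 | (E)-1-(5-bromo-2-hydroxy-3-methoxyphenyl)-3-(dimethylamino)prop-2-en-1-one | CN(C)/C=C/C(=O)c1cc(Br)cc(OC)c1O | intermediate (not isolated)
4 | 6-bromo-8-methoxy-4H-chromen-4-one | O=c1ccoc2c(OC)cc(Br)cc12 | intermediate
5 | 2,6-dimethoxy-4-(4,4,5,5-tetramethyl-1,3,2-dioxaborolan-2-yl)phenol | COc1cc(B2OC(C)(C)C(C)(C)O2)cc(OC)c1O | starting material
6 | 2,6-dimethoxy-4-(4,4,5,5-tetramethyl-1,3,2-dioxaborolan-2-yl)phenyl pivalate | COc1cc(B2OC(C)(C)C(C)(C)O2)cc(OC)c1OC(=O)C(C)(C)C | intermediate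
7 | [3,5-dimethoxy-4-(pivaloyloxy)phenyl]boronic acid | COc1cc(B(O)O)cc(OC)c1OC(=O)C(C)(C)C | intermediate
8 | (2S)-6-bromo-2-[3,5-dimethoxy-4-(pivaloyloxy)phenyl]-8-methoxychroman-4-one | O=C1C[C@@H](c2cc(OC)c(OC(=O)C(C)(C)C)c(OC)c2)Oc2c(OC)cc(Br)cc12 | intermediate
9 | (2S)-6-bromo-2-[3,5-dimethoxy-4-(pivaloyloxy)phenyl]-4,8-dimethoxy-2H-chromene | COC1=C[C@@H](c2cc(OC)c(OC(=O)C(C)(C)C)c(OC)c2)Oc2c(OC)cc(Br)cc12 | intermediate (not isolated)
10 | (2R,3R)-3-[acetoxy(phenyl)-λ3-iodanyl]-6-bromo-2-[3,5-dimethoxy-4-(pivaloyloxy)phenyl]-4,4,8-trimethoxychromane (iodine trans to the C2 aryl group; drawn with acetate as the second ligand on iodine) | COC1(OC)[C@H](I(OC(C)=O)c2ccccc2)[C@@H](c2cc(OC)c(OC(=O)C(C)(C)C)c(OC)c2)Oc2c(OC)cc(Br)cc12 | intermediate (not isolated)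
11 | methyl (2S,3S)-5-bromo-2-[3,5-dimethoxy-4-(pivaloyloxy)phenyl]-7-methoxy-2,3-dihydro-1-benzofuran-3-carboxylate (trans) | COc1cc([C@H]2Oc3c(OC)cc(Br)cc3[C@@H]2C(=O)OC)cc(OC)c1OC(=O)C(C)(C)C | intermediate
12 | 4-[(2S,3R)-5-bromo-3-(hydroxymethyl)-7-methoxy-2,3-dihydro-1-benzofuran-2-yl]-2,6-dimethoxyphenol | COc1cc([C@H]2Oc3c(OC)cc(Br)cc3[C@@H]2CO)cc(OC)c1O | intermediate
13 | tributyl(1-ethoxyvinyl)stannane | CCOC(=C)[Sn](CCCC)(CCCC)CCCC | starting material
14 | 4-[(2S,3R)-5-(1-ethoxyvinyl)-3-(hydroxymethyl)-7-methoxy-2,3-dihydro-1-benzofuran-2-yl]-2,6-dimethoxyphenol | COc1cc([C@H]2Oc3c(OC)cc(C(=C)OCC)cc3[C@@H]2CO)cc(OC)c1O | intermediate (not isolated)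
15 | 1-[(2S,3R)-2-(4-hydroxy-3,5-dimethoxyphenyl)-3-(hydroxymethyl)-7-methoxy-2,3-dihydro-1-benzofuran-5-yl]ethanone | COc1cc([C@H]2Oc3c(OC)cc(C(C)=O)cc3[C@@H]2CO)cc(OC)c1O | target

## Step count and least certain steps

Total step count: 8. Longest linear sequence: 6 (steps 1, 2, 5, 6, 7, 8; the boronic acid branch, steps 3, 4, 5, 6, 7, 8, is equally long).

**Step 6 (key step).** Several things can go wrong.
- Iodane 10 may lose iodobenzene by dehydrogenation across C2–C3, or ring B may migrate from C2 to C3 in place of C4a.
- The migration of C4a may be slowed by the bromine meta to it.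
- Enol ether formation may be incomplete, because the C4 carbonyl is deactivated by conjugation with O1.
- Acid-promoted opening and reclosure of the pyranone ring may erode the C2 configuration.

Fallback, a Wolff ring contraction that moves the same carbon. Setting out from 8, deprotonation with LiN(SiMe3)2 in THF at −78 °C and trapping with CF3CO2CH2CF3 would give the 3-trifluoroacetyl ketone F1. MsN3 and Et3N in MeCN would convert it by detrifluoroacetylative diazo transfer into the 3-diazo ketone F2. Irradiation at 365 nm in methanol should trigger the Wolff rearrangement, in which C4a migrates from C4 to the carbene carbon C3, and methanol would add to the ring-contracted ketene. The ester would form as a mixture of 11 and its cis ester F3. DBU in toluene would equilibrate F3 to the trans ester, and the route is rejoined at 11.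

**Step 5.** The donor-substituted chromone may turn over slowly while boronic acid 7 is consumed by protodeboronation. The enantioselectivity may be lower than on unsubstituted chromones, or of the opposite sense. Oxidative addition into the C–Br bond becomes possible if zerovalent palladium accumulates.

Fallback, resolution in place of asymmetric catalysis. Setting out from 4 and 7, the same addition run with the achiral ligand 2,2'-bipyridine and Pd(OCOCF3)2 should give the racemic flavanone F4. Asymmetric transfer hydrogenation with RuCl(p-cymene)(TsDPEN) and HCO2H/Et3N would follow, stopped near half conversion and using the catalyst enantiomer that reduces the 2R ketone faster. This would turn that enantiomer into the cis alcohol F5, which is removed by chromatography, and leave 8, where the route is rejoined.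

**Step 8.** Oxidative addition into the electron-rich C–Br bond para to O1 may be slow, with catalyst decay and reduction of the bromide as the competing process. During enol ether hydrolysis the acid may ionise the para-hydroxybenzylic C2–O1 bond and epimerise C2.

Fallback, aryllithium acylation in place of cross-coupling. Setting out from 12, TBSCl and imidazole in DMF would give the bis-silyl ether F6. Bromine–lithium exchange with t-BuLi in THF at −78 °C and quenching with N-methoxy-N-methylacetamide would give the silylated ketone F7. Bu4NF buffered with acetic acid would remove both silyl groups and give 15.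

**Step 7.** The hydride may slowly reduce the C–Br bond, which would remove the handle for the acetyl group. Cleavage of the hindered pivalate may lag behind ester reduction. The phenoxide formed in the aluminate mixture may open the benzylic ether if the mixture warms.

Fallback, reversed order. Setting out from 11, Stille coupling with 13 under the conditions of step 8, without the acid treatment, would give the enol ether ester F8. LiAlH4 in THF at 0 °C would then reduce the ester and the pivalate in a molecule that no longer has a C–Br bond and give 14, where the route is rejoined; dilute acid converts 14 into 15.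

## Further compounds

F1 | step 6 | (2S)-6-bromo-2-[3,5-dimethoxy-4-(pivaloyloxy)phenyl]-8-methoxy-3-(trifluoroacetyl)chroman-4-one (C3 epimers, largely enolised) | O=C1C(C(=O)C(F)(F)F)[C@@H](c2cc(OC)c(OC(=O)C(C)(C)C)c(OC)c2)Oc2c(OC)cc(Br)cc12
F2 | step 6 | (2R)-6-bromo-3-diazo-2-[3,5-dimethoxy-4-(pivaloyloxy)phenyl]-8-methoxychroman-4-one | O=C1C(=[N+]=[N-])[C@@H](c2cc(OC)c(OC(=O)C(C)(C)C)c(OC)c2)Oc2c(OC)cc(Br)cc12
F3 | step 6 | methyl (2S,3R)-5-bromo-2-[3,5-dimethoxy-4-(pivaloyloxy)phenyl]-7-methoxy-2,3-dihydro-1-benzofuran-3-carboxylate (cis) | COc1cc([C@H]2Oc3c(OC)cc(Br)cc3[C@H]2C(=O)OC)cc(OC)c1OC(=O)C(C)(C)C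
F4 | step 5 | racemic 6-bromo-2-[3,5-dimethoxy-4-(pivaloyloxy)phenyl]-8-methoxychroman-4-one | O=C1CC(c2cc(OC)c(OC(=O)C(C)(C)C)c(OC)c2)Oc2c(OC)cc(Br)cc12
F5 | step 5 | 4-[(2R,4R)-6-bromo-4-hydroxy-8-methoxychroman-2-yl]-2,6-dimethoxyphenyl pivalate (cis) | O[C@@H]1C[C@H](c2cc(OC)c(OC(=O)C(C)(C)C)c(OC)c2)Oc2c(OC)cc(Br)cc12
F6 | step 8 | {4-[(2S,3R)-5-bromo-3-[(tert-butyldimethylsilyloxy)methyl]-7-methoxy-2,3-dihydro-1-benzofuran-2-yl]-2,6-dimethoxyphenoxy}(tert-butyl)dimethylsilane | COc1cc([C@H]2Oc3c(OC)cc(Br)cc3[C@@H]2CO[Si](C)(C)C(C)(C)C)cc(OC)c1O[Si](C)(C)C(C)(C)C
F7 | step 8 | 1-{(2S,3R)-2-[4-(tert-butyldimethylsilyloxy)-3,5-dimethoxyphenyl]-3-[(tert-butyldimethylsilyloxy)methyl]-7-methoxy-2,3-dihydro-1-benzofuran-5-yl}ethanone | COc1cc([C@H]2Oc3c(OC)cc(C(C)=O)cc3[C@@H]2CO[Si](C)(C)C(C)(C)C)cc(OC)c1O[Si](C)(C)C(C)(C)C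
F8 | step 7 | methyl (2S,3S)-2-[3,5-dimethoxy-4-(pivaloyloxy)phenyl]-5-(1-ethoxyvinyl)-7-methoxy-2,3-dihydro-1-benzofuran-3-carboxylate | COc1cc([C@H]2Oc3c(OC)cc(C(=C)OCC)cc3[C@@H]2C(=O)OC)cc(OC)c1OC(=O)C(C)(C)C
A1 | alternative 1 | 1-{3-[2-(tert-butyldimethylsilyloxy)-1-(4-methylphenylsulfonyl)ethyl]-4-hydroxy-5-methoxyphenyl}ethanone (racemic) | CC(=O)c1cc(OC)c(O)c(C(CO[Si](C)(C)C(C)(C)C)S(=O)(=O)c2ccc(C)cc2)c1
A2 | alternative 1 | 1-[4-(tert-butyldimethylsilyloxy)-3,5-dimethoxybenzyl]-trans-2,5-dimethylthiolan-1-ium trifluoromethanesulfonate (from one enantiomer of the sulfide, whose configuration the SMILES omits) | CC1CCC(C)[S+]1Cc1cc(OC)c(O[Si](C)(C)C(C)(C)C)c(OC)c1.[O-]S(=O)(=O)C(F)(F)F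
A3 | alternative 1 | 1-{(2S,3R)-2-[4-(tert-butyldimethylsilyloxy)-3,5-dimethoxyphenyl]-3-[(tert-butyldimethylsilyloxy)methyl]-7-methoxy-2,3-dihydro-1-benzofuran-5-yl}ethanone | COc1cc([C@H]2Oc3c(OC)cc(C(C)=O)cc3[C@@H]2CO[Si](C)(C)C(C)(C)C)cc(OC)c1O[Si](C)(C)C(C)(C)C
A4 | alternative 2 | 5-acetyl-2-{[(1S)-1-[3,5-dimethoxy-4-(triisopropylsilyloxy)phenyl]prop-2-en-1-yl]oxy}-3-methoxybenzenediazonium tetrafluoroborate | CC(=O)c1cc(OC)c(O[C@@H](C=C)c2cc(OC)c(O[Si](C(C)C)(C(C)C)C(C)C)c(OC)c2)c([N+]#N)c1.F[B-](F)(F)F
A5 | alternative 2 | 1-{(2S,3R)-2-[3,5-dimethoxy-4-(triisopropylsilyloxy)phenyl]-7-methoxy-3-[(2,2,6,6-tetramethylpiperidin-1-yl)oxymethyl]-2,3-dihydro-1-benzofuran-5-yl}ethanone | COc1cc([C@H]2Oc3c(OC)cc(C(C)=O)cc3[C@@H]2CON2C(C)(C)CCCC2(C)C)cc(OC)c1O[Si](C(C)C)(C(C)C)C(C)C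
A6 | alternative 3 | 1-{4-fluoro-3-[(1S,2R)-1-hydroxy-1-[3,5-dimethoxy-4-(methoxymethoxy)phenyl]-3-(trityloxy)propan-2-yl]-5-methoxyphenyl}ethanone | COc1cc([C@@H](O)[C@@H](COC(c2ccccc2)(c2ccccc2)c2ccccc2)c2cc(C(C)=O)cc(OC)c2F)cc(OC)c1OCOC
A7 | alternative 3 | 1-{(2S,3R)-2-[3,5-dimethoxy-4-(methoxymethoxy)phenyl]-7-methoxy-3-(trityloxymethyl)-2,3-dihydro-1-benzofuran-5-yl}ethanone | COc1cc([C@H]2Oc3c(OC)cc(C(C)=O)cc3[C@@H]2COC(c2ccccc2)(c2ccccc2)c2ccccc2)cc(OC)c1OCOC
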